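The plan cuts C5–C10 together with C6–C7 (abietane numbering), the two bonds that tie C5–C6 to the bridgeheads of the 2-oxabicyclo[2.2.2]octene built from C7, O, C20, C10 and the aromatic bond C8–C9. That bicycle is the retron of an intramolecular Diels–Alder reaction between an o-quinoid 2-benzopyran-3-one and a vinyl group tethered to C10 through C1–C4. One thermal operation closes rings A and B, makes the quaternary C10 and sets C5, C7 and C10 from the acetoxy stereocentre C2. The precursor is an o-formylarylacetic acid carrying a (4R)-4-acetoxy-6,6-dimethyloct-7-enoic chain; the lactone bridge is afterwards reduced to the C20–O–C7 ether.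

Key step: step 8

Remark: abietane numbering is used throughout (C2 = acetoxy carbon, C5/C10 = ring-fusion carbons, C7 = benzylic O–CH, C20 = O–CH2). The descriptor of the acetoxy carbon changes between open-chain and cyclic compounds only because the CIP ranking changes. Compounds 1, 9 and 10 (10 as a THF solution) are taken as commercial.

Step 1
Reactants: 1 3-bromo-4,5-dihydroxybenzaldehyde
Product: 2 7-bromo-2,2-diphenyl-1,3-benzodioxole-5-carbaldehyde
Conditions: Ph2CCl2, Ph2O, 170 °C
Reagents that add atoms: dichlorodiphenylmethane ClC(Cl)(c1ccccc1)c1ccccc1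
Why: Ketalisation of a catechol with a gem-dichloride is driven by loss of HCl and should give a benzophenone ketal that is stable to organolithiums, hydride and hot acetic anhydride and is removable by hydrogenolysis.

Step 2
Reactants: 2 7-bromo-2,2-diphenyl-1,3-benzodioxole-5-carbaldehyde
Product: 3 7-isopropyl-2,2-diphenyl-1,3-benzodioxole-5-carbaldehyde
Conditions: i-PrZnBr, Pd(OAc)2 (cat.), CPhos (cat.), THF/toluene, rt
Reagents that add atoms: isopropylzinc bromide CC(C)[Zn]Br
Why: Negishi coupling of a secondary alkylzinc halide with an aryl bromide should proceed without attack on the aldehyde, the biarylphosphine ligand favouring reductive elimination over β-hydride isomerisation to the n-propyl product.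

Step 3
Reactants: 3 7-isopropyl-2,2-diphenyl-1,3-benzodioxole-5-carbaldehyde
Product: 4 6-(dimethoxymethyl)-4-isopropyl-2,2-diphenyl-1,3-benzodioxole
Conditions: HC(OMe)3, MeOH, TsOH (cat.), rt; Et3N
Reagents that add atoms: trimethyl orthoformate COC(OC)OC
Why: Acid-catalysed acetalisation with the orthoformate as water scavenger should mask the aldehyde and at the same time install a directing group for metalation.

Step 4
Reactants: 4 6-(dimethoxymethyl)-4-isopropyl-2,2-diphenyl-1,3-benzodioxole
Product: 6 2-[5-(dimethoxymethyl)-7-isopropyl-2,2-diphenyl-1,3-benzodioxol-4-yl]ethan-1-ol, via aryllithium 5 (not isolated)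
Conditions: n-BuLi, TMEDA, Et2O, −20 to 0 °C; oxirane (THF solution), −78 °C to rt; H2O
Reagents that add atoms: oxirane C1CO1
Why: Directed ortho-metalation should occur at the only ring position flanked by two coordinating groups (acetal and dioxole oxygen, the future C9), and the aryllithium should open oxirane by SN2 to deliver the two carbons that become C10 and C20.

Step 5
Reactants: 6 2-[5-(dimethoxymethyl)-7-isopropyl-2,2-diphenyl-1,3-benzodioxol-4-yl]ethan-1-ol
Product: 8 2-[5-(dimethoxymethyl)-7-isopropyl-2,2-diphenyl-1,3-benzodioxol-4-yl]acetic acid, via arylacetaldehyde 7 (not isolated)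
Conditions: TEMPO (cat.), NaOCl (cat.), NaClO2, MeCN/phosphate buffer pH 6.7, 35 °C; acidify to pH 5
Reagents that add atoms: sodium chlorite [Na+].[O-]Cl=O
Why: The oxoammonium-catalysed chlorite oxidation should take the primary alcohol through the aldehyde to the acid near neutral pH, where the dimethyl acetal and the ketal survive and ring chlorination is kept low.

Step 6
Reactants: 9 (S)-epichlorohydrin; 10 prenylmagnesium chloride
Product: 12 (S)-2-(2,2-dimethylbut-3-en-1-yl)oxirane, via chlorohydrin 11 (not isolated)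
Conditions: THF, −40 to 0 °C; then 3 M aq. NaOH, Bu4NHSO4 (cat.), rt
Reagents that add atoms: none
Why: Allylic Grignard reagents open epoxides by the SE2′ path, so the prenyl reagent should deliver its tertiary carbon to the epoxide CH2 (reverse prenylation), and base then closes the chlorohydrin onto the CH2Cl carbon without touching the stereocentre, which stays (S).

Step 7
Reactants: 8 2-[5-(dimethoxymethyl)-7-isopropyl-2,2-diphenyl-1,3-benzodioxol-4-yl]acetic acid; 12 (S)-2-(2,2-dimethylbut-3-en-1-yl)oxirane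
Product: 16 (4R)-4-acetoxy-2-(5-formyl-7-isopropyl-2,2-diphenyl-1,3-benzodioxol-4-yl)-6,6-dimethyloct-7-enoic acid (both C2 epimers), via dilithium enediolate 13 (not isolated), via dilithium hydroxy carboxylate 14 (not isolated), via acetoxy acid dimethyl acetal 15 (not isolated)
Conditions: LDA (2.2 equiv), THF, −78 to 0 °C; 12, 0 °C to rt; Ac2O, 0 °C; then 1 M HCl, THF, rt
Reagents that add atoms: acetic anhydride CC(=O)OC(C)=O
Why: The enediolate of an arylacetic acid should open the terminal epoxide at CH2 (carboxylic acid dianion alkylation), and because a carboxylate cannot be attacked the alkoxide persists and is acetylated in the flask before dilute acid frees the acid and hydrolyses the acetal; the acetoxy carbon is untouched and the new centre at C10 is destroyed in step 8.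

Step 8
Reactants: 16 (4R)-4-acetoxy-2-(5-formyl-7-isopropyl-2,2-diphenyl-1,3-benzodioxol-4-yl)-6,6-dimethyloct-7-enoic acid
Product: 19 (2S,5S,7S,10R)-2-acetoxy-11,12-(diphenylmethylenedioxy)abieta-8,11,13-trien-20,7-olide, via 1-acetoxyisochroman-3-one 17 (not isolated), via 2-benzopyran-3-one 18 (not isolated)
Conditions: Ac2O/xylene (1:4), 0.005 M, 135 °C
Reagents that add atoms: none
Why: Acetic anhydride should convert the o-formylarylacetic acid into its cyclic pseudo-acid acetate 17, which loses acetic acid to the o-quinoid 2-benzopyran-3-one 18, whose diene C7=C8–C9=C10 adds the tethered C5=C6 vinyl group in an intramolecular Diels–Alder reaction that restores the aromatic ring C. The closest known reaction type is the generation of 2-benzopyran-3-ones from o-acylarylacetic acids in hot acetic anhydride and their inter- and intramolecular trapping by unactivated alkenes. Ring A closes in the fused mode of a type 1 intramolecular Diels–Alder reaction (six-membered, tether C1–C4 in a chair), ring B is the new cyclohexene of the [4+2] adduct, and the bridge C20(=O)–O–C7 is carried over from the pyranone. C7 and C10 are set as a cis pair by suprafacial addition across the cyclic diene, and C5 by the exo placement of C4 over the lactone bridge, since the endo mode would press the gem-dimethyl group against the peri oxygen at C11; this gives the trans A/B fusion. The absolute sense comes from C2: only the diene face that keeps the acetoxy group equatorial avoids a 1,3-diaxial contact with the axial C4 methyl and C20, and that face leads to the (5S,7S,10R) adduct. The step needs the cycloaddition to outrun dimerisation and tautomerisation of 18, which high dilution and the gem-dimethyl effect of C4 should secure.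

Step 9
Reactants: 19 (2S,5S,7S,10R)-2-acetoxy-11,12-(diphenylmethylenedioxy)abieta-8,11,13-trien-20,7-olide
Product: 20 (2S,5S,7S,10R)-11,12-(diphenylmethylenedioxy)abieta-8,11,13-triene-2,7,20-triol (2α,7β)
Conditions: LiAlH4, THF, 0 to 50 °C; aq. NaOH work-up
Reagents that add atoms: none
Why: Hydride reduction should open the bridged lactone to the 7,20-diol and cleave the acetate in the same operation, with no stereocentre touched.

Step 10
Reactants: 20 (2S,5S,7S,10R)-11,12-(diphenylmethylenedioxy)abieta-8,11,13-triene-2,7,20-triol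
Product: 21 (2S,5S,7S,10R)-7,20-epoxy-11,12-(diphenylmethylenedioxy)abieta-8,11,13-trien-2-ol
Conditions: CSA (cat.), CH2Cl2, 4 Å MS, rt
Reagents that add atoms: none
Why: Acid should ionise the benzylic C7–OH (cation stabilised by the para oxygen at C12) and the C20 hydroxyl held on the β face by C10 traps it in an SN1 cycloetherification, the bicyclic geometry allowing only the 7β,20-ether while the equatorial C2–OH cannot reach C7.

Step 11
Reactants: 21 (2S,5S,7S,10R)-7,20-epoxy-11,12-(diphenylmethylenedioxy)abieta-8,11,13-trien-2-ol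
Product: 22 (2S,5S,7S,10R)-2-acetoxy-7,20-epoxy-11,12-(diphenylmethylenedioxy)abieta-8,11,13-triene
Conditions: Ac2O, pyridine, DMAP (cat.), CH2Cl2, rt
Reagents that add atoms: acetic anhydride CC(=O)OC(C)=O
Why: DMAP-catalysed acylation of the only free hydroxyl (secondary, equatorial) should proceed with retention at C2 while the catechol is still masked.

Step 12
Reactants: 22 (2S,5S,7S,10R)-2-acetoxy-7,20-epoxy-11,12-(diphenylmethylenedioxy)abieta-8,11,13-triene
Product: 23 (2S,5S,7S,10R)-2-acetoxy-7,20-epoxyabieta-8,11,13-triene-11,12-diol (target)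
Conditions: H2 (1 atm), Pd(OH)2/C, EtOAc/MeOH, rt, under Ar on work-up
Reagents that add atoms: none
Why: Hydrogenolysis of the doubly benzylic diphenylmethylene ketal should be much faster than cleavage of the hindered bridged C7–O ether, and the acetate is inert, so the catechol is freed under neutral conditions.

Compound list
1 | 3-bromo-4,5-dihydroxybenzaldehyde | O=Cc1cc(Br)c(O)c(O)c1 | starting material
2 | 7-bromo-2,2-diphenyl-1,3-benzodioxole-5-carbaldehyde | O=Cc1cc(Br)c2OC(c3ccccc3)(c3ccccc3)Oc2c1 | intermediate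
3 | 7-isopropyl-2,2-diphenyl-1,3-benzodioxole-5-carbaldehyde | O=Cc1cc(C(C)C)c2OC(c3ccccc3)(c3ccccc3)Oc2c1 | intermediate
4 | 6-(dimethoxymethyl)-4-isopropyl-2,2-diphenyl-1,3-benzodioxole | COC(OC)c1cc(C(C)C)c2OC(c3ccccc3)(c3ccccc3)Oc2c1 | intermediate
5 | [5-(dimethoxymethyl)-7-isopropyl-2,2-diphenyl-1,3-benzodioxol-4-yl]lithium | COC(OC)c1cc(C(C)C)c2OC(c3ccccc3)(c3ccccc3)Oc2c1[Li] | intermediate
6 | 2-[5-(dimethoxymethyl)-7-isopropyl-2,2-diphenyl-1,3-benzodioxol-4-yl]ethan-1-ol | COC(OC)c1cc(C(C)C)c2OC(c3ccccc3)(c3ccccc3)Oc2c1CCO | intermediate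
7 | 2-[5-(dimethoxymethyl)-7-isopropyl-2,2-diphenyl-1,3-benzodioxol-4-yl]acetaldehyde | COC(OC)c1cc(C(C)C)c2OC(c3ccccc3)(c3ccccc3)Oc2c1CC=O | intermediate
8 | 2-[5-(dimethoxymethyl)-7-isopropyl-2,2-diphenyl-1,3-benzodioxol-4-yl]acetic acid | COC(OC)c1cc(C(C)C)c2OC(c3ccccc3)(c3ccccc3)Oc2c1CC(=O)O | intermediate
9 | (S)-epichlorohydrin, (S)-2-(chloromethyl)oxirane | ClC[C@@H]1CO1 | starting material
10 | prenylmagnesium chloride (3-methylbut-2-en-1-ylmagnesium chloride) | CC(C)=CC[Mg]Cl | starting material
11 | (S)-1-chloro-4,4-dimethylhex-5-en-2-ol (present as its magnesium alkoxide) | ClC[C@@H](O)CC(C)(C)C=C | intermediate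
12 | (S)-2-(2,2-dimethylbut-3-en-1-yl)oxirane | C=CC(C)(C)C[C@H]1CO1 | intermediate
13 | dilithium enediolate of 8 | COC(OC)c1cc(C(C)C)c2OC(c3ccccc3)(c3ccccc3)Oc2c1C=C(O[Li])O[Li] | intermediate
14 | dilithium salt of (4R)-2-[5-(dimethoxymethyl)-7-isopropyl-2,2-diphenyl-1,3-benzodioxol-4-yl]-4-hydroxy-6,6-dimethyloct-7-enoic acid | COC(OC)c1cc(C(C)C)c2OC(c3ccccc3)(c3ccccc3)Oc2c1C(C(=O)O[Li])C[C@@H](O[Li])CC(C)(C)C=C | intermediate
15 | (4R)-4-acetoxy-2-[5-(dimethoxymethyl)-7-isopropyl-2,2-diphenyl-1,3-benzodioxol-4-yl]-6,6-dimethyloct-7-enoic acid | COC(OC)c1cc(C(C)C)c2OC(c3ccccc3)(c3ccccc3)Oc2c1C(C(=O)O)C[C@@H](OC(C)=O)CC(C)(C)C=C | intermediate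
16 | (4R)-4-acetoxy-2-(5-formyl-7-isopropyl-2,2-diphenyl-1,3-benzodioxol-4-yl)-6,6-dimethyloct-7-enoic acid (both C2 epimers) | O=Cc1cc(C(C)C)c2OC(c3ccccc3)(c3ccccc3)Oc2c1C(C(=O)O)C[C@@H](OC(C)=O)CC(C)(C)C=C | intermediate
17 | 1-acetoxy-4-[(2R)-2-acetoxy-4,4-dimethylhex-5-en-1-yl]-7-isopropyl-5,6-(diphenylmethylenedioxy)isochroman-3-one | CC(=O)OC1OC(=O)C(C[C@@H](OC(C)=O)CC(C)(C)C=C)c2c1cc(C(C)C)c1OC(c3ccccc3)(c3ccccc3)Oc21 | intermediate
18 | 4-[(2S)-2-acetoxy-4,4-dimethylhex-5-en-1-yl]-7-isopropyl-5,6-(diphenylmethylenedioxy)-3H-2-benzopyran-3-one | O=C1OC=C2C=C(C(C)C)C3=C(C2=C1C[C@@H](OC(C)=O)CC(C)(C)C=C)OC(c2ccccc2)(c2ccccc2)O3 | intermediate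
19 | (2S,5S,7S,10R)-2-acetoxy-11,12-(diphenylmethylenedioxy)abieta-8,11,13-trien-20,7-olide | CC(=O)O[C@H]1CC(C)(C)[C@@H]2C[C@@H]3OC(=O)[C@@]2(C1)c1c3cc(C(C)C)c4OC(c5ccccc5)(c5ccccc5)Oc14 | intermediate
20 | (2S,5S,7S,10R)-11,12-(diphenylmethylenedioxy)abieta-8,11,13-triene-2,7,20-triol | O[C@H]1CC(C)(C)[C@@H]2C[C@H](O)c3cc(C(C)C)c4OC(c5ccccc5)(c5ccccc5)Oc4c3[C@@]2(CO)C1 | intermediate
21 | (2S,5S,7S,10R)-7,20-epoxy-11,12-(diphenylmethylenedioxy)abieta-8,11,13-trien-2-ol | O[C@H]1CC(C)(C)[C@@H]2C[C@@H]3OC[C@@]2(C1)c1c3cc(C(C)C)c4OC(c5ccccc5)(c5ccccc5)Oc14 | intermediate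
22 | (2S,5S,7S,10R)-2-acetoxy-7,20-epoxy-11,12-(diphenylmethylenedioxy)abieta-8,11,13-triene | CC(=O)O[C@H]1CC(C)(C)[C@@H]2C[C@@H]3OC[C@@]2(C1)c1c3cc(C(C)C)c4OC(c5ccccc5)(c5ccccc5)Oc14 | intermediate
23 | (2S,5S,7S,10R)-2-acetoxy-7,20-epoxyabieta-8,11,13-triene-11,12-diol | CC(=O)O[C@H]1CC(C)(C)[C@@H]2C[C@@H]3OC[C@@]2(C1)c1c3cc(C(C)C)c(O)c1O | target

Total step count: 12. Longest linear sequence: 11 (steps 1–5 and 7–12; step 6 is a one-step branch).

Steps most likely to fail

1. Step 8. The o-quinoid pyranone may dimerise, tautomerise under the acetic acid present, or add the unactivated vinyl group too slowly; the endo (cis-fused) mode may also compete. The fallback makes the diene by photoenolisation instead of dehydration and sets out from 16. Esterification with TMSCHN2 (MeOH/toluene, 0 °C) should give the methyl ester F1. Irradiation at 350 nm in degassed toluene should transfer the C10 hydrogen to the formyl oxygen and give the photoenol F2, a hydroxy-o-quinodimethane that is trapped by the tethered vinyl group in the same chair-like, acetoxy-equatorial mode to give the 7-hydroxy ester F3. CSA in toluene at 80 °C should lactonise either C7 epimer of F3 through the benzylic cation, and the route is rejoined at 19.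

2. Step 7. The doubly ortho-substituted enediolate may open the epoxide slowly, and on addition of the anhydride the alkoxide may lactonise onto the mixed anhydride before it is acetylated. The fallback accepts the lactone and sets out from 8 and 12. The same dianion alkylation (through 13 and 14), worked up with 1 M HCl and without anhydride, should give the γ-lactone aldehyde F4. One equivalent of KOH in aqueous THF opens it to the potassium hydroxy carboxylate F5, which is alkylated in DMF with allyl bromide to the hydroxy allyl ester F6 and acetylated at once (Ac2O, pyridine, DMAP, 0 °C) to the acetoxy allyl ester F7. Pd(PPh3)4 with PhSiH3 in CH2Cl2 cleaves the allyl ester under neutral conditions, and the route is rejoined at 16.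

3. Step 6. The prenyl reagent may attack through its primary carbon (linear product), and direct displacement of chloride would erode the enantiomeric purity. The fallback replaces 9 and 10 and does not rely on an allylic organometallic. Commercial methyl 3,3-dimethylpent-4-enoate F8 is reduced with DIBAL-H (CH2Cl2, −78 °C) to 3,3-dimethylpent-4-enal F9. Methylenation with Me3S+ I−/NaH in DMSO/THF (Corey–Chaykovsky) gives the racemic epoxide F10. Hydrolytic kinetic resolution with (S,S)-(salen)Co(III)OAc and 0.55 equiv of water should leave the (S)-epoxide, and the route is rejoined at 12.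

Further compounds
F1 | step 8 | methyl (4R)-4-acetoxy-2-(5-formyl-7-isopropyl-2,2-diphenyl-1,3-benzodioxol-4-yl)-6,6-dimethyloct-7-enoate | O=Cc1cc(C(C)C)c2OC(c3ccccc3)(c3ccccc3)Oc2c1C(C(=O)OC)C[C@@H](OC(C)=O)CC(C)(C)C=C
F2 | step 8 | photoenol of F1 (hydroxy-o-quinodimethane with C7(OH)=C8 and C9=C10) | OC=C1C=C(C(C)C)C2=C(C1=C(C(=O)OC)C[C@@H](OC(C)=O)CC(C)(C)C=C)OC(c1ccccc1)(c1ccccc1)O2
F3 | step 8 | methyl (2S,5S,10R)-2-acetoxy-7-hydroxy-11,12-(diphenylmethylenedioxy)abieta-8,11,13-trien-20-oate (C7 epimers) | CC(=O)O[C@H]1CC(C)(C)[C@@H]2CC(O)c3cc(C(C)C)c4OC(c5ccccc5)(c5ccccc5)Oc4c3[C@@]2(C(=O)OC)C1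
F4 | step 7 | (5R)-5-(2,2-dimethylbut-3-en-1-yl)-3-(5-formyl-7-isopropyl-2,2-diphenyl-1,3-benzodioxol-4-yl)dihydrofuran-2(3H)-one (both C3 epimers) | O=Cc1cc(C(C)C)c2OC(c3ccccc3)(c3ccccc3)Oc2c1C1C[C@H](CC(C)(C)C=C)OC1=O
F5 | step 7 | potassium (4R)-2-(5-formyl-7-isopropyl-2,2-diphenyl-1,3-benzodioxol-4-yl)-4-hydroxy-6,6-dimethyloct-7-enoate | O=Cc1cc(C(C)C)c2OC(c3ccccc3)(c3ccccc3)Oc2c1C(C(=O)[O-])C[C@@H](O)CC(C)(C)C=C.[K+]
F6 | step 7 | allyl (4R)-2-(5-formyl-7-isopropyl-2,2-diphenyl-1,3-benzodioxol-4-yl)-4-hydroxy-6,6-dimethyloct-7-enoate | O=Cc1cc(C(C)C)c2OC(c3ccccc3)(c3ccccc3)Oc2c1C(C(=O)OCC=C)C[C@@H](O)CC(C)(C)C=C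
F7 | step 7 | allyl (4R)-4-acetoxy-2-(5-formyl-7-isopropyl-2,2-diphenyl-1,3-benzodioxol-4-yl)-6,6-dimethyloct-7-enoate | O=Cc1cc(C(C)C)c2OC(c3ccccc3)(c3ccccc3)Oc2c1C(C(=O)OCC=C)C[C@@H](OC(C)=O)CC(C)(C)C=C
F8 | step 6 | methyl 3,3-dimethylpent-4-enoate | COC(=O)CC(C)(C)C=C
F9 | step 6 | 3,3-dimethylpent-4-enal | O=CCC(C)(C)C=C
F10 | step 6 | rac-2-(2,2-dimethylbut-3-en-1-yl)oxirane | C=CC(C)(C)CC1CO1
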